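## Analysis of the target

The target is a cis-fused eremophilane, numbered the eremophilane way throughout: ring A is C1, C2 (ketone), C3, C4 (methyl C15), C5 (methyl C14) and C10 (H); ring B is C5, C6, C7 (isopropenyl, C11–C13), C8 (acetate), C9 (3-methylbut-2-enoate, "senecioate") and C10. Its six stereocentres are contiguous, (4S,5R,7R,8R,9S,10S): H-10, C14, C15 and the isopropenyl group lie on one face (called β below) and both acyloxy groups on the other (α), so the cis-diol sits on the concave side of the cis-decalin. In the ring B chair that keeps C14 and the isopropenyl group equatorial, O8 is equatorial and O9 is axial and syn-axial to C4, so the two hydroxyls of the parent diol differ in reactivity. Sensitive points are the conjugated senecioate (base, hydride), two different esters on a cis-diol (acyl migration), the isopropenyl alkene (it competes in every oxidation and would slide into conjugation if C8 became a carbonyl) and the ketone. The hard parts are the quaternary C5 between the stereocentres C4 and C10, the vicinal cis methyl groups, a diol on the more hindered face, and telling two alkenes and two secondary hydroxyls apart. The strategy rests on two features. First, C7, C10 and C5 of ring B lie around a C8=C9 cyclohexene retron, with C1–C4 of ring A as a four-atom bridge from C10 to C5, which is the pattern of an intramolecular Diels–Alder adduct. Second, C14 and C15 are cis on the adjacent carbons C5 and C4, so they can be held in one five-membered ring while the bicycle forms.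

## Retrosynthetic reasoning

**Esters and ketone last.** Target 31 comes from ketal 30 by hydrolysis; 30 comes from hydroxy acetate 28 and acid chloride 29, and 28 from diol 27. The ketone stays masked to the end because hydride and enolate chemistry is used before. O8 is acetylated first because it is the equatorial, accessible hydroxyl; the hindered axial O9 then takes the senecioate under forcing acylation.

**The α-cis-diol from the C8=C9 alkene.** Reagents reach the cis-fused bicycle from its convex β-face, so direct cis-dihydroxylation would give the wrong diol. The oxygen atoms are therefore brought in through the β-epoxide 21. It is opened from the α-face by a carboxylate (23), and the remaining β C–O bond is inverted by participation of that ester (26). Either regiochemistry of opening leads to the same bridged cation, so only the face of epoxidation matters. That face, and the choice of C8=C9 over the isopropenyl alkene, is set by the C14 hydroxyl of diol 20. The two primary hydroxyls of 20 are carried as sulfonates (22–26) and reduced to the C14 and C15 methyl groups in the step that frees diol 27.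

**A lactone between C14 and C15.** Diol 20 is the reduction product of γ-lactone 19 (C14 carbonyl, C15–O). The lactone is there for stereochemical reasons. In the cycloaddition the tether stands on the inside position of the diene and must be exo on the dienophile, so the C5 carbonyl is endo. It then lies antiperiplanar to C1 across the forming C5–C10 bond, i.e. equatorial on the nascent ring A. A free C4 methyl that is cis to it would have to be axial; the easier chair with an equatorial methyl leads to the 4-epi series. Tying C15 to C14 in a five-membered ring removes that choice, at no cost in steps, since C14 has to be deoxygenated in any case.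

**Key disconnection.** In 19 the bonds C5–C10 and C6–C7 are cut, which opens both rings at once and leads to tetraene 18: an α-methylene-γ-butyrolactone (C5=C6) linked through C4 and the ketal-bearing chain C3–C1 to a (9Z,7E)-diene that carries the isopropenyl group. Cutting here gives an acyclic precursor with a single stereocentre (C4). The forward reaction has to form the quaternary centre, the cis ring fusion and C7 in one step and to leave C8=C9 where the diol is needed.

**The tetraene.** The exocyclic methylene of 18 is added last to lactone 15, because it would not survive ylide chemistry. The C9=C10 alkene of 15 is cut by a Wittig disconnection into phosphonium salt 13 and dienal 3. A non-stabilised ylide is the reliable way to the Z alkene, and the E alkene comes ready-made in 3, which is made from 1 and 2.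

**The stereocentre.** Salt 13 comes from chloride 12, whose lactone is the Baeyer–Villiger product of the prochiral cyclobutanone 11. This desymmetrisation sets C4 and makes C14, C5, C4 and C15 in their final connectivity. Cyclobutanone 11 comes from alkene 7 and dichloroketene 9 (from 8) through 10, and 7 from ketone 6, the acylation product of 4 and 5.

## Alternatives that were turned down

**Alternative 1:** The disconnection is the C9–C10 bond of ring B and leads to the prochiral dienone aldehyde A1, with ring A present as the dienone. In the forward step a chiral triazolylidene carbene turns the aldehyde carbon C9 into an acyl anion equivalent that adds to C10 of one of the two enantiotopic enones (intramolecular Stetter reaction) to give the cis-fused enedione A2.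
- In its favour: A1 is a few steps from simple aromatics, C5 and C10 arise in one catalytic enantioselective step, the C9 oxygen is in place, and the C3=C4 enone is a handle for the C4 methyl. On absolute stereocontrol it is stronger than the chosen strategy, which sets its controlling centre earlier in a separate desymmetrisation.
- Against: A2 lacks C15, the isopropenyl group and the C8 oxygen. C4 (a conjugate addition that must come cis to C14), C7, C8 and the C9 carbinol would each be set in separate operations on a flexible cis-decalin with two ketones to distinguish. Six-membered carbocyclic Stetter closures are also less favourable than five-membered ones.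
- In comparison, the chosen strategy delivers both rings, three stereocentres, the isopropenyl group and a correctly placed C8=C9 alkene in one step.

**Alternative 2:** The disconnection cuts C5–C6 and reconnects C3 to C8, which folds ring B back into a bicyclo[2.2.2]octenone framework of the kind that a masked o-benzoquinone gives by cycloaddition. In the forward step the potassium alkoxide of the tertiary C8 carbinol undergoes an anionic oxy-Cope shift (C3–C8 breaks, C5–C6 forms), and protonation of the enolate at C7 gives A3.
- In its favour: it is very short, the cis fusion follows from the bicyclic template, and A3 already carries both methyl carbons, the isopropenyl group and oxygen at C8 and C9. On oxygenation pattern and on step count to the skeleton it is stronger than the chosen strategy.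
- Against: it is racemic unless an auxiliary or a resolution is added. C7 is created by protonation next to the C8 ketone, where it can epimerise and the isopropenyl alkene can move into conjugation. C4 must be set by reducing C3=C4 in the presence of the isopropenyl group. Two carbonyl-level carbons must be reduced to the α,α-diol and then differentiated, and the C2 oxygen must be adjusted.
- In comparison, the chosen strategy offers a C7 centre fixed by alkene geometry and never adjacent to a carbonyl, a C4 centre set before the rings exist and locked to C5, and catalytic absolute control.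

**Alternative 3:** The disconnection is the transannular C5–C10 bond and leads to the ten-membered dienedione A4. In the forward step, metal-hydride hydrogen-atom transfer to C6 of the C5=C6 alkene gives a tertiary C5 radical that adds across the ring to C10 of the enedione (Giese-type), which closes both six-membered rings and gives A5.
- In its favour: radical addition suits the congested C5–C10 bond at least as well as a cycloaddition with a 1,1-disubstituted dienophile, and C2 and C9 are oxygenated.
- Against: A4, with a stereocentre and two defined alkenes in a medium ring, is itself a demanding target. The ring fusion and the C4/C5 relationship would depend on the conformations of a flexible ten-membered ring. Both ends of the enedione are acceptors, so C5–C1 closure to a hydroazulenone competes. The isopropenyl group cannot be present, since it is the better hydrogen-atom acceptor, so C7 and C8 would have to be built afterwards.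
- In comparison, the chosen strategy fixes regiochemistry by the tether and stereochemistry by alkene geometry and a ring, and its precursor is acyclic.

Key step: step 10

Remark on the chemistry (assumption): in step 6 the antipode of the chiral ligand is taken to be the one that inserts oxygen into the enantiotopic bond leading to (S)-12; both antipodes are accessible.

## Route

Step 1
Reactants: 1 methacrolein; 2 (formylmethylene)triphenylphosphorane
Product: 3 (2E)-4-methylpenta-2,4-dienal
Conditions: 1 (3 equiv), PhMe, 80 °C
Reagents that add atoms: none
Why: Wittig olefination with a stabilised formyl ylide should give the (E)-enal; an excess of the volatile aldehyde 1 suppresses a second homologation of the product.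

Step 2
Reactants: 4 3-chloropropanoyl chloride; 5 allyltrimethylsilane
Product: 6 1-chlorohex-5-en-3-one
Conditions: AlCl3, CH2Cl2, −78 °C
Reagents that add atoms: none
Why: Lewis acid-mediated acylation of an allylsilane (attack at the γ-carbon with loss of the silyl group) should give the β,γ-unsaturated ketone; the low temperature and a cold, non-basic quench keep the alkene out of conjugation and the β-chloride in place.

Step 3
Reactants: 6 1-chlorohex-5-en-3-one
Product: 7 2-(2-chloroethyl)-2-(prop-2-en-1-yl)-1,3-dioxolane
Conditions: Me3SiOCH2CH2OSiMe3, Me3SiOTf (cat.), CH2Cl2, −78 → −20 °C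
Reagents that add atoms: 1,2-bis(trimethylsilyloxy)ethane, C[Si](C)(C)OCCO[Si](C)(C)C
Why: Silyl triflate-catalysed ketalisation with the bis-silyl ether of the diol is aprotic and irreversible, so neither loss of HCl nor migration of the alkene should compete.

Step 4
Reactants: 7 2-(2-chloroethyl)-2-(prop-2-en-1-yl)-1,3-dioxolane; 8 trichloroacetyl chloride
Product: 10 rac-2,2-dichloro-3-{[2-(2-chloroethyl)-1,3-dioxolan-2-yl]methyl}cyclobutan-1-one, via dichloroketene 9 (not isolated)
Conditions: Zn(Cu), POCl3, Et2O, rt, ultrasound
Reagents that add atoms: none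
Why: Zinc dechlorinates 8 to dichloroketene, which adds to the unactivated terminal alkene in a thermal [2+2] cycloaddition with the CCl2 carbon bonded to the substituted alkene carbon; POCl3 binds the ZnCl2 formed and spares the ketal. The ring carbon that becomes C4 is formed racemic here and is made prochiral in step 5.

Step 5
Reactants: 10 rac-2,2-dichloro-3-{[2-(2-chloroethyl)-1,3-dioxolan-2-yl]methyl}cyclobutan-1-one
Product: 11 3-{[2-(2-chloroethyl)-1,3-dioxolan-2-yl]methyl}cyclobutan-1-one
Conditions: Zn, NH4Cl, MeOH, rt
Reagents that add atoms: none
Why: Zinc reduces α-chloro ketones through the zinc enolate; the primary alkyl chloride and the ketal are inert, and the product is an achiral, prochiral cyclobutanone.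

Step 6
Reactants: 11 3-{[2-(2-chloroethyl)-1,3-dioxolan-2-yl]methyl}cyclobutan-1-one
Product: 12 (4S)-4-{[2-(2-chloroethyl)-1,3-dioxolan-2-yl]methyl}oxolan-2-one
Conditions: Sc(OTf)3 (5 mol %), chiral N,N′-dioxide ligand (6 mol %), mCPBA, EtOAc, −20 °C
Reagents that add atoms: 3-chloroperbenzoic acid, OOC(=O)c1cccc(Cl)c1
Why: Enantioselective Baeyer–Villiger oxidation of a prochiral 3-substituted cyclobutanone: the chiral Lewis acid complex distinguishes the two enantiotopic C(O)–CH2 bonds in the migration step of the Criegee adduct, and this sets C4 of the target as the (S)-lactone.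

Step 7
Reactants: 12 (4S)-4-{[2-(2-chloroethyl)-1,3-dioxolan-2-yl]methyl}oxolan-2-one
Product: 13 {2-[2-({(3S)-5-oxooxolan-3-yl}methyl)-1,3-dioxolan-2-yl]ethyl}triphenylphosphonium iodide
Conditions: PPh3, NaI, MeCN, 80 °C
Reagents that add atoms: triphenylphosphine, c1ccc(cc1)P(c1ccccc1)c1ccccc1; sodium iodide, [Na+].[I-]
Why: Finkelstein exchange gives the primary iodide in situ, which quaternises the phosphine by SN2; the lactone and the ketal are inert.

Step 8
Reactants: 13 {2-[2-({(3S)-5-oxooxolan-3-yl}methyl)-1,3-dioxolan-2-yl]ethyl}triphenylphosphonium iodide; 3 (2E)-4-methylpenta-2,4-dienal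
Product: 15 (4S)-4-({2-[(2Z,4E)-6-methylhepta-2,4,6-trien-1-yl]-1,3-dioxolan-2-yl}methyl)oxolan-2-one, via ylide 14 (not isolated)
Conditions: NaN(SiMe3)2 (1.0 equiv), THF, −78 °C; then 3, −78 → 0 °C
Reagents that add atoms: none
Why: Wittig reaction of a non-stabilised ylide under lithium-free conditions: kinetically controlled oxaphosphetane formation should give the (Z)-alkene at C9=C10, and the (E)-alkene of 3 is carried through. The phosphonium α-hydrogens are more acidic than those of the lactone, so one equivalent of base forms only the ylide.

Step 9
Reactants: 15 (4S)-4-({2-[(2Z,4E)-6-methylhepta-2,4,6-trien-1-yl]-1,3-dioxolan-2-yl}methyl)oxolan-2-one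
Product: 18 (4S)-3-methylidene-4-({2-[(2Z,4E)-6-methylhepta-2,4,6-trien-1-yl]-1,3-dioxolan-2-yl}methyl)oxolan-2-one, via Mannich base 16 (not isolated), via ammonium iodide 17 (not isolated)
Conditions: LiN(iPr)2, THF, −78 °C; CH2=NMe2+ I−, −78 °C → rt; then MeI, MeOH, rt; then NaHCO3 (aq), CH2Cl2, rt
Reagents that add atoms: N,N-dimethylmethyleneiminium iodide, C=[N+](C)C.[I-]
Why: Mannich aminomethylation of the lactone enolate, exhaustive methylation and base-induced Hofmann-type loss of trimethylamine is the standard route to α-methylene lactones; C4 is β to the carbonyl and is not touched.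

Step 10
Reactants: 18 (4S)-3-methylidene-4-({2-[(2Z,4E)-6-methylhepta-2,4,6-trien-1-yl]-1,3-dioxolan-2-yl}methyl)oxolan-2-one
Product: 19 (4S,5R,7S,10R)-2,2-(ethylenedioxy)eremophila-8,11-dien-14,15-olide (cis-fused; H-10, C14, C15 and isopropenyl all β)
Conditions: PhMe (0.005 M), BHT (5 mol %), 150 °C, sealed tube
Reagents that add atoms: none
Why: A concerted but asynchronous intramolecular [4+2] cycloaddition (type 1 intramolecular Diels–Alder reaction of a 1,7,9-decatriene), in which the electrophilic methylene carbon C6 bonds to C7 ahead of C5–C10; the closest known reaction types are intramolecular Diels–Alder reactions of (Z)-dienes, which give cis-fused bicycles, and Diels–Alder additions to α-methylene-γ-butyrolactones. Ring B is closed by the cycloaddition itself as the C8=C9 cyclohexene (bonds C5–C10 and C6–C7), and ring A is closed in the fused mode as the six-membered ring of the four-atom tether C1–C4, folded chair-like, by the same C5–C10 bond. C10: the tether stands on the (Z), inside position of the diene and can reach C5 only in the exo-tether, endo-carbonyl transition state, which gives the cis ring fusion. C7: the (7E) geometry keeps the isopropenyl group outside, so it ends cis to H-10 and to the endo carbonyl carbon C14. C5: the diene can reach only the face of the methylene lactone on which the C3 arm of C4 stands, and since C14 and C15 belong to the same five-membered lactone they must end cis on ring A whatever the shape of the tether, so the (S) centre at C4 fixes the absolute configuration of all three new centres. The step needs regioselectivity, which the tether length secures (the diene C8=C7–C11=C12 would have to close an eight-membered ring), and it must outrun the [1,5]-hydrogen shift of the (Z)-diene and bimolecular cycloaddition, which the s-cis-locked exocyclic dienophile, high dilution and a radical inhibitor are meant to secure.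

Step 11
Reactants: 19 (4S,5R,7S,10R)-2,2-(ethylenedioxy)eremophila-8,11-dien-14,15-olide
Product: 20 2,2-(ethylenedioxy)eremophila-8,11-diene-14,15-diol (ring configuration of 19)
Conditions: LiAlH4, THF, 0 °C → rt
Reagents that add atoms: none
Why: Hydride reduction of the γ-lactone to the 1,4-diol frees the C14 hydroxyl that directs the next step; ketal and alkenes are untouched.

Step 12
Reactants: 20 2,2-(ethylenedioxy)eremophila-8,11-diene-14,15-diol
Product: 21 8β,9β-epoxy-2,2-(ethylenedioxy)eremophil-11-ene-14,15-diol
Conditions: VO(acac)2 (cat.), tBuOOH, CH2Cl2, 0 °C → rt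
Reagents that add atoms: tert-butyl hydroperoxide, CC(C)(C)OO
Why: Hydroxyl-directed epoxidation: the vanadium alkoxide of the C14 hydroxyl (a cyclohex-3-enylmethanol, bishomoallylic) delivers oxygen to the β-face of C8=C9, which is also the convex face. The isopropenyl group is one carbon further from either hydroxyl, and the hydroperoxide alone does not epoxidise isolated alkenes.

Step 13
Reactants: 21 8β,9β-epoxy-2,2-(ethylenedioxy)eremophil-11-ene-14,15-diol
Product: 22 8β,9β-epoxy-2,2-(ethylenedioxy)eremophil-11-ene-14,15-diyl dimethanesulfonate
Conditions: MsCl, Et3N, CH2Cl2, 0 °C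
Reagents that add atoms: methanesulfonyl chloride, CS(=O)(=O)Cl
Why: Sulfonylation through the sulfene is fast even at the neopentyl C14 hydroxyl; it activates C14 and C15 for reduction and removes free hydroxyls before the acid-mediated step.

Step 14
Reactants: 22 8β,9β-epoxy-2,2-(ethylenedioxy)eremophil-11-ene-14,15-diyl dimethanesulfonate
Product: 23 9α-acetoxy-2,2-(ethylenedioxy)-8β-hydroxyeremophil-11-ene-14,15-diyl dimethanesulfonate
Conditions: AcOH, NaOAc, 80 °C
Reagents that add atoms: acetic acid, CC(=O)O
Why: Acid-assisted SN2 opening of the epoxide by acetate from the α-face; trans-diaxial (Fürst–Plattner) opening in the chair with C14 and isopropenyl equatorial places acetate at C9 and the hydroxyl at C8. Should the regioisomer form, it gives the same bridged cation in step 15.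

Step 15
Reactants: 23 9α-acetoxy-2,2-(ethylenedioxy)-8β-hydroxyeremophil-11-ene-14,15-diyl dimethanesulfonate
Product: 26 9α-acetoxy-2,2-(ethylenedioxy)-8α-hydroxyeremophil-11-ene-14,15-diyl dimethanesulfonate, via triflate 24 (not isolated), via acetoxonium triflate 25 (not isolated)
Conditions: Tf2O, pyridine, CH2Cl2, −30 °C → rt; then H2O
Reagents that add atoms: water, O
Why: The axial C8 triflate is displaced from the α-face by the carbonyl oxygen of the antiperiplanar C9 acetate (neighbouring-group participation, inversion at C8), and the cis-fused 1,3-dioxolan-2-ylium ion is hydrolysed through its orthoacid to the cis hydroxy ester, as in the second half of a Woodward cis-hydroxylation. The intramolecular capture is expected to outrun elimination towards C7.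

Step 16
Reactants: 26 9α-acetoxy-2,2-(ethylenedioxy)-8α-hydroxyeremophil-11-ene-14,15-diyl dimethanesulfonate
Product: 27 2,2-(ethylenedioxy)eremophil-11-ene-8α,9α-diol
Conditions: LiEt3BH (excess), THF, 0 °C → reflux; then H2O
Reagents that add atoms: none
Why: Hydride displaces both primary mesylates by SN2 (C15 readily, the neopentyl C14 on heating) and cleaves the acetate, so both methyl groups and the free α-diol appear in one operation. The alkoxides at C8 and C9 lie on the face opposite to C14 and are trans to C15 across ring A, so they cannot displace the sulfonates.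

Step 17
Reactants: 27 2,2-(ethylenedioxy)eremophil-11-ene-8α,9α-diol
Product: 28 8α-acetoxy-2,2-(ethylenedioxy)eremophil-11-en-9α-ol
Conditions: Ac2O (1.1 equiv), pyridine, CH2Cl2, 0 °C
Reagents that add atoms: acetic anhydride, CC(=O)OC(C)=O
Why: Site-selective acylation: the equatorial C8 hydroxyl is much more accessible than the axial C9 hydroxyl, which is flanked by the ring fusion and syn-axial to C4; the equatorial acetate is also the thermodynamic site, so acyl migration should not erode the result.

Step 18
Reactants: 28 8α-acetoxy-2,2-(ethylenedioxy)eremophil-11-en-9α-ol; 29 3-methylbut-2-enoyl chloride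
Product: 30 8α-acetoxy-2,2-(ethylenedioxy)-9α-(3-methylbut-2-enoyloxy)eremophil-11-ene
Conditions: DMAP, pyridine, CH2Cl2, rt → 40 °C
Reagents that add atoms: none
Why: Nucleophilic catalysis through the acylpyridinium ion esterifies the hindered axial hydroxyl; pyridine is used instead of a trialkylamine to avoid the vinylketene pathway that would deconjugate the senecioate.

Step 19
Reactants: 30 8α-acetoxy-2,2-(ethylenedioxy)-9α-(3-methylbut-2-enoyloxy)eremophil-11-ene
Product: 31 (4S,5R,7R,8R,9S,10S)-8α-acetoxy-9α-(3-methylbut-2-enoyloxy)eremophil-11-en-2-one (CNP0150397.1)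
Conditions: PPTS, acetone–H2O, 50 °C
Reagents that add atoms: water, O
Why: Mild acid-catalysed ketal hydrolysis frees the C2 ketone; the esters and the isopropenyl group tolerate it, and no stereocentre is α to the new carbonyl.

## Compound list

1 | methacrolein | CC(=C)C=O | starting material
2 | (formylmethylene)triphenylphosphorane | O=CC=P(c1ccccc1)(c1ccccc1)c1ccccc1 | starting material
3 | (2E)-4-methylpenta-2,4-dienal | CC(=C)/C=C/C=O | intermediate
4 | 3-chloropropanoyl chloride | ClCCC(Cl)=O | starting material
5 | allyltrimethylsilane | C=CC[Si](C)(C)C | starting material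
6 | 1-chlorohex-5-en-3-one | ClCCC(=O)CC=C | intermediate
7 | 2-(2-chloroethyl)-2-(prop-2-en-1-yl)-1,3-dioxolane | ClCCC1(CC=C)OCCO1 | intermediate
8 | trichloroacetyl chloride | ClC(Cl)(Cl)C(Cl)=O | starting material
9 | dichloroketene (not isolated) | ClC(Cl)=C=O | intermediate
10 | rac-2,2-dichloro-3-{[2-(2-chloroethyl)-1,3-dioxolan-2-yl]methyl}cyclobutan-1-one | ClCCC1(CC2CC(=O)C2(Cl)Cl)OCCO1 | intermediate
11 | 3-{[2-(2-chloroethyl)-1,3-dioxolan-2-yl]methyl}cyclobutan-1-one | ClCCC1(CC2CC(=O)C2)OCCO1 | intermediate
12 | (4S)-4-{[2-(2-chloroethyl)-1,3-dioxolan-2-yl]methyl}oxolan-2-one | O=C1C[C@H](CC2(CCCl)OCCO2)CO1 | intermediate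
13 | {2-[2-({(3S)-5-oxooxolan-3-yl}methyl)-1,3-dioxolan-2-yl]ethyl}triphenylphosphonium iodide | O=C1C[C@H](CC2(CC[P+](c3ccccc3)(c3ccccc3)c3ccccc3)OCCO2)CO1.[I-] | intermediate
14 | ylide of 13 (not isolated) | O=C1C[C@H](CC2(CC=P(c3ccccc3)(c3ccccc3)c3ccccc3)OCCO2)CO1 | intermediate
15 | (4S)-4-({2-[(2Z,4E)-6-methylhepta-2,4,6-trien-1-yl]-1,3-dioxolan-2-yl}methyl)oxolan-2-one | O=C1C[C@H](CC2(C/C=C\C=C\C(C)=C)OCCO2)CO1 | intermediate
16 | (4S)-3-[(dimethylamino)methyl] derivative of 15, C3 epimers (not isolated) | O=C1C(CN(C)C)[C@H](CC2(C/C=C\C=C\C(C)=C)OCCO2)CO1 | intermediate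
17 | trimethylammonium iodide of 16 (not isolated) | O=C1C(C[N+](C)(C)C)[C@H](CC2(C/C=C\C=C\C(C)=C)OCCO2)CO1.[I-] | intermediate
18 | (4S)-3-methylidene-4-({2-[(2Z,4E)-6-methylhepta-2,4,6-trien-1-yl]-1,3-dioxolan-2-yl}methyl)oxolan-2-one | O=C1C(=C)[C@H](CC2(C/C=C\C=C\C(C)=C)OCCO2)CO1 | intermediate
19 | (4S,5R,7S,10R)-2,2-(ethylenedioxy)eremophila-8,11-dien-14,15-olide | C=C(C)[C@H]1C[C@@]2(C(=O)O5)[C@H](CC3(OCCO3)C[C@@H]2C5)C=C1 | intermediate
20 | 2,2-(ethylenedioxy)eremophila-8,11-diene-14,15-diol | C=C(C)[C@H]1C[C@@]2(CO)[C@H](CC3(OCCO3)C[C@@H]2CO)C=C1 | intermediate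
21 | 8β,9β-epoxy-2,2-(ethylenedioxy)eremophil-11-ene-14,15-diol | C=C(C)[C@H]1C[C@@]2(CO)[C@H](CC3(OCCO3)C[C@@H]2CO)[C@@H](O4)[C@H]14 | intermediate
22 | 8β,9β-epoxy-2,2-(ethylenedioxy)eremophil-11-ene-14,15-diyl dimethanesulfonate | C=C(C)[C@H]1C[C@@]2(COS(C)(=O)=O)[C@H](CC3(OCCO3)C[C@@H]2COS(C)(=O)=O)[C@@H](O4)[C@H]14 | intermediate
23 | 9α-acetoxy-2,2-(ethylenedioxy)-8β-hydroxyeremophil-11-ene-14,15-diyl dimethanesulfonate | C=C(C)[C@H]1C[C@@]2(COS(C)(=O)=O)[C@H](CC3(OCCO3)C[C@@H]2COS(C)(=O)=O)[C@H](OC(C)=O)[C@H]1O | intermediate
24 | 8β-trifluoromethanesulfonate of 23 (not isolated) | C=C(C)[C@H]1C[C@@]2(COS(C)(=O)=O)[C@H](CC3(OCCO3)C[C@@H]2COS(C)(=O)=O)[C@H](OC(C)=O)[C@H]1OS(=O)(=O)C(F)(F)F | intermediate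
25 | 8α,9α-bridged 2-methyl-1,3-dioxolan-2-ylium triflate (not isolated) | C=C(C)[C@H]1C[C@@]2(COS(C)(=O)=O)[C@H](CC3(OCCO3)C[C@@H]2COS(C)(=O)=O)[C@H](OC(C)=[O+]4)[C@@H]14.[O-]S(=O)(=O)C(F)(F)F | intermediate
26 | 9α-acetoxy-2,2-(ethylenedioxy)-8α-hydroxyeremophil-11-ene-14,15-diyl dimethanesulfonate | C=C(C)[C@H]1C[C@@]2(COS(C)(=O)=O)[C@H](CC3(OCCO3)C[C@@H]2COS(C)(=O)=O)[C@H](OC(C)=O)[C@@H]1O | intermediate
27 | 2,2-(ethylenedioxy)eremophil-11-ene-8α,9α-diol | C=C(C)[C@H]1C[C@@]2(C)[C@H](CC3(OCCO3)C[C@@H]2C)[C@H](O)[C@@H]1O | intermediate
28 | 8α-acetoxy-2,2-(ethylenedioxy)eremophil-11-en-9α-ol | C=C(C)[C@H]1C[C@@]2(C)[C@H](CC3(OCCO3)C[C@@H]2C)[C@H](O)[C@@H]1OC(C)=O | intermediate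
29 | 3-methylbut-2-enoyl chloride | CC(C)=CC(Cl)=O | starting material
30 | 8α-acetoxy-2,2-(ethylenedioxy)-9α-(3-methylbut-2-enoyloxy)eremophil-11-ene | C=C(C)[C@H]1C[C@@]2(C)[C@H](CC3(OCCO3)C[C@@H]2C)[C@H](OC(=O)C=C(C)C)[C@@H]1OC(C)=O | intermediate
31 | (4S,5R,7R,8R,9S,10S)-8α-acetoxy-9α-(3-methylbut-2-enoyloxy)eremophil-11-en-2-one | C=C(C)[C@H]1C[C@@]2(C)[C@H](CC(=O)C[C@@H]2C)[C@H](OC(=O)C=C(C)C)[C@@H]1OC(C)=O | target

## Step count and least certain steps

Total: 19 steps. Longest linear sequence: 18 steps (steps 2–19); step 1 supplies dienal 3 for the convergent step 8.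

**Step 10 (key step).** The cycloaddition may be outrun by the [1,5]-hydrogen shift of the (Z)-diene (C1–H to C7), by Z→E isomerisation, or by intermolecular cycloaddition. The reason is that the s-cis form of a (Z)-diene is strained, and that in the chair-like tether the C15 methylene is syn-axial to one ketal oxygen, which raises the barrier. Fallback: setting out from 18, the dioxolane is removed (PPTS, wet acetone) to give the keto tetraenolide (4S)-3-methylidene-4-[(4Z,6E)-8-methyl-2-oxonona-4,6,8-trien-1-yl]oxolan-2-one F1, which has no axial substituent at C2. It is used at once and activated with Me2AlCl (2.2 equiv, CH2Cl2, −78 °C), so that the Lewis acid-promoted cycloaddition proceeds far below the temperature of the hydrogen shift and gives 2-oxoeremophila-8,11-dien-14,15-olide F2. Ketalisation under the conditions of step 3 returns to 19.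

**Step 16.** Hydride may attack sulfur instead of carbon at the neopentyl C14 mesylate (S–O cleavage) or displace it too slowly, because SN2 at a carbon next to the quaternary C5 is strongly retarded. Fallback: setting out from 26, the product of this failure mode is 2,2-(ethylenedioxy)eremophil-11-ene-8α,9α,14-triol F3, in which C15 is already a methyl group. Its primary hydroxyl is oxidised selectively (Cu(MeCN)4OTf, 2,2′-bipyridine, TEMPO, N-methylimidazole, air, MeCN) to 2,2-(ethylenedioxy)-8α,9α-dihydroxyeremophil-11-en-14-al F4. Wolff–Kishner reduction (N2H4·H2O, KOH, diethylene glycol, 200 °C) then gives 27; C7 is by then only singly allylic and the diol is trans to C14.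

**Step 15.** E2 loss of the axial C8 triflate with the antiperiplanar, allylic H-7 may compete with participation of the acetate. Fallback: setting out from 23, Swern oxidation (iPr2NEt as base, −78 °C) gives 9α-acetoxy-2,2-(ethylenedioxy)-8-oxoeremophil-11-ene-14,15-diyl dimethanesulfonate F5. Immediate Luche reduction (NaBH4, CeCl3·7H2O, MeOH, −78 °C) delivers hydride axially from the β-face, anti to the axial C9 acetate, to give the equatorial 8α-alcohol 26. The cold, buffered handling is meant to prevent enolisation towards C7.

**Step 12.** Chemoselectivity may be lost (epoxidation of the isopropenyl group) or the direction may be incomplete, because the directing hydroxyl is three carbons from the alkene. Fallback: setting out from 19, saponification (LiOH, aq THF) and iodolactonisation of the C14 carboxylate (I2, KI, NaHCO3) should engage only C8=C9, as in cyclohex-3-enecarboxylic acids, and give 2,2-(ethylenedioxy)-15-hydroxy-8α-iodoeremophil-11-en-14,9β-olide F6. K2CO3 in MeOH opens the bridged lactone; the C9 alkoxide displaces iodide to form the β-epoxide, and the C15 hydroxyl re-closes the γ-lactone to give 8β,9β-epoxy-2,2-(ethylenedioxy)eremophil-11-en-14,15-olide F7. LiBH4 reduces the lactone and returns to 21.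

**Step 6.** Enantioselection may be insufficient, because the 3-substituent is a flexible alkyl chain. Fallback: setting out from 11, oxidation with mCPBA alone gives racemic 4-{[2-(2-chloroethyl)-1,3-dioxolan-2-yl]methyl}oxolan-2-one F8. Selenenylation (LiN(iPr)2, PhSeBr) gives 4-{[2-(2-chloroethyl)-1,3-dioxolan-2-yl]methyl}-3-(phenylselanyl)oxolan-2-one F9, and oxidative syn-elimination (H2O2) gives 4-{[2-(2-chloroethyl)-1,3-dioxolan-2-yl]methyl}furan-2(5H)-one F10. Copper hydride-catalysed asymmetric conjugate reduction of this β-substituted butenolide (CuCl, NaOtBu, p-tol-BINAP of the appropriate antipode, polymethylhydrosiloxane, PhMe) returns to 12.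

**Step 17.** Site selectivity may be incomplete (acylation at O9 or at both oxygens) if the difference between the equatorial and axial hydroxyls is smaller than expected. Fallback: setting out from 27, Bu2SnO (PhMe, reflux, removal of water) gives the 8α,9α-O-dibutylstannylene acetal F11, in which the equatorial oxygen is the more nucleophilic one; AcCl at 0 °C then gives 28.

## Further compounds

F1 | step 10 | (4S)-3-methylidene-4-[(4Z,6E)-8-methyl-2-oxonona-4,6,8-trien-1-yl]oxolan-2-one | O=C1C(=C)[C@H](CC(=O)C/C=C\C=C\C(C)=C)CO1
F2 | step 10 | 2-oxoeremophila-8,11-dien-14,15-olide (configuration of 19) | C=C(C)[C@H]1C[C@@]2(C(=O)O5)[C@H](CC(=O)C[C@@H]2C5)C=C1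
F3 | step 16 | 2,2-(ethylenedioxy)eremophil-11-ene-8α,9α,14-triol | C=C(C)[C@H]1C[C@@]2(CO)[C@H](CC3(OCCO3)C[C@@H]2C)[C@H](O)[C@@H]1O
F4 | step 16 | 2,2-(ethylenedioxy)-8α,9α-dihydroxyeremophil-11-en-14-al | C=C(C)[C@H]1C[C@@]2(C=O)[C@H](CC3(OCCO3)C[C@@H]2C)[C@H](O)[C@@H]1O
F5 | step 15 | 9α-acetoxy-2,2-(ethylenedioxy)-8-oxoeremophil-11-ene-14,15-diyl dimethanesulfonate | C=C(C)[C@H]1C[C@@]2(COS(C)(=O)=O)[C@H](CC3(OCCO3)C[C@@H]2COS(C)(=O)=O)[C@H](OC(C)=O)C1=O
F6 | step 12 | 2,2-(ethylenedioxy)-15-hydroxy-8α-iodoeremophil-11-en-14,9β-olide | C=C(C)[C@H]1C[C@@]2(C(=O)O6)[C@H](CC3(OCCO3)C[C@@H]2CO)[C@@H]6[C@@H]1I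
F7 | step 12 | 8β,9β-epoxy-2,2-(ethylenedioxy)eremophil-11-en-14,15-olide | C=C(C)[C@H]1C[C@@]2(C(=O)O5)[C@H](CC3(OCCO3)C[C@@H]2C5)[C@@H](O4)[C@H]14
F8 | step 6 | rac-4-{[2-(2-chloroethyl)-1,3-dioxolan-2-yl]methyl}oxolan-2-one | O=C1CC(CC2(CCCl)OCCO2)CO1
F9 | step 6 | 4-{[2-(2-chloroethyl)-1,3-dioxolan-2-yl]methyl}-3-(phenylselanyl)oxolan-2-one (racemic, diastereomers) | O=C1C([Se]c2ccccc2)C(CC3(CCCl)OCCO3)CO1
F10 | step 6 | 4-{[2-(2-chloroethyl)-1,3-dioxolan-2-yl]methyl}furan-2(5H)-one | O=C1C=C(CC2(CCCl)OCCO2)CO1
F11 | step 17 | 8α,9α-O-dibutylstannylene acetal of 27 | C=C(C)[C@H]1C[C@@]2(C)[C@H](CC3(OCCO3)C[C@@H]2C)[C@H](O4)[C@@H]1O[Sn]4(CCCC)CCCC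
A1 | alternative 1 | 4-methyl-4-(4-oxobutyl)cyclohexa-2,5-dien-1-one | O=CCCCC1(C)C=CC(=O)C=C1
A2 | alternative 1 | cis-fused 5-methyldecal-3-ene-2,9-dione (target numbering) | C1C[C@@]2(C)[C@H](CC(=O)C=C2)C(=O)C1
A3 | alternative 2 | cis-fused 9,9-dimethoxy-2-(tert-butyldimethylsilyloxy)eremophila-3,11-dien-8-one | C=C(C)[C@H]1C[C@@]2(C)[C@H](C[C@H](O[Si](C)(C)C(C)(C)C)C=C2C)C(OC)(OC)C1=O
A4 | alternative 3 | (4S)-4,5-dimethylcyclodeca-1(10),5-diene-2,9-dione, both alkenes E (target numbering) | O=C1C[C@H](C)/C(C)=C/CCC(=O)/C=C/1
A5 | alternative 3 | cis-fused 4,5-dimethyldecalin-2,9-dione (target numbering) | C1C[C@@]2(C)[C@H](CC(=O)C[C@@H]2C)C(=O)C1
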